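**Retrosynthetic overview**

1. Last disconnection: both oxepan-3-one rings (O1–C2(CH3)2–C3(=O)–C4–C5–C5a–C9a) are opened at C2–C3, the bond between the gem-dimethyl carbon and the ketone carbon. C3 becomes the aldehyde of a CH2CH2CHO arm on C5a, C2 the internal carbon of a prop-1-en-2-yl ether on the C9a oxygen, and one carbene-catalysed hydroacylation closes both rings together (22 → 25). Enabling feature: in each ring the ketone carbon C3 is bonded directly to the ether-bearing carbon C2(CH3)2, and the C9a–O bond and the C5a arm are trans-diequatorial on the cyclohexane chair, so an acyl-anion carbon and an enol-ether carbon lie within 7-exo reach.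
2. The two tertiary acetates are epimeric. Ring A (axial O) comes from equatorial CH3 addition to a ketone; ring B (equatorial O) from methylenation, equatorial epoxidation and hydride opening, after mono-functionalisation of the twofold-symmetric diketone 14.
3. Both cyclohexanones, the CH2CH2 bridge and six stereocentres come from a two-directional Lewis-acid epoxide/silyl enol ether cyclisation of 12, itself assembled from two epoxy acylsilanes 10, vinyllithium and iodine (Brook rearrangement, oxidative dimerisation).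
4. Absolute configuration: one Sharpless epoxidation of the (E)-allylic alcohol 5, made by carboalumination of a pentynyl silyl ether.
5. Order of ring formation: the two carbocycles together (step 7), then the two oxepanones together (step 17).

Key step: step 17

Remark: read from the SMILES, the two bicyclic halves are not equivalent (both are 5aS,6S,9aS, but the acetoxy carbon C7 is R in one half and S in the other), so the symmetry must be broken once (step 9). Carbocycle locants used below: C1 = CH carrying the bridge, C2 = quaternary C(CH3), C3 = CH–O, C6 = carbonyl or tertiary O carbon; in every ring the C2–CH3, the C3–O bond and the bridge CH2 are on one face, the C2 side chain and C1–H on the other.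

**Route**

Step 1
Reactants: 1 pent-4-yn-1-ol
Product: 2 tert-butyl(pent-4-yn-1-yloxy)diphenylsilane
Conditions: TBDPSCl, imidazole, CH2Cl2, 0 °C → rt
Reagents that add atoms: tert-butyl(chloro)diphenylsilane, CC(C)(C)[Si](Cl)(c1ccccc1)c1ccccc1
Why: Standard silylation of the primary alcohol; the bulky, weakly Lewis-basic silyl ether should survive the organoaluminium and Lewis-acid steps ahead.

Step 2
Reactants: 2 tert-butyl(pent-4-yn-1-yloxy)diphenylsilane
Product: 5 (E)-6-[(tert-butyldiphenylsilyl)oxy]-3-methylhex-2-en-1-ol, via alkenylalane 3 (not isolated), via lithium alanate 4 (not isolated)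
Conditions: AlMe3, Cp2ZrCl2 (25 mol%), CH2Cl2, 0 °C → rt; n-BuLi, THF, −78 °C; (CH2O)n, −78 °C → rt
Reagents that add atoms: trimethylaluminium, C[Al](C)C; formaldehyde (as paraformaldehyde), C=O
Why: Negishi zirconium-catalysed syn-carboalumination puts CH3 on the internal and Al on the terminal alkyne carbon, and the derived alanate adds to formaldehyde with retention, so only the (E)-trisubstituted allylic alcohol should form.

Step 3
Reactants: 5 (E)-6-[(tert-butyldiphenylsilyl)oxy]-3-methylhex-2-en-1-ol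
Product: 6 [(2S,3S)-3-{3-[(tert-butyldiphenylsilyl)oxy]propyl}-3-methyloxiran-2-yl]methanol
Conditions: Ti(OiPr)4 (10 mol%), L-(+)-diethyl tartrate (12 mol%), t-BuOOH, 4 Å MS, CH2Cl2, −20 °C
Reagents that add atoms: tert-butyl hydroperoxide, CC(C)(C)OO
Why: Sharpless asymmetric epoxidation; with L-(+)-diethyl tartrate the (E)-allylic alcohol is epoxidised on the face that gives the (2S,3S)-epoxide (as for geraniol), which fixes the C–O stereocentre and the configuration of the future quaternary carbon.

Step 4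
Reactants: 6 [(2S,3S)-3-{3-[(tert-butyldiphenylsilyl)oxy]propyl}-3-methyloxiran-2-yl]methanol
Product: 8 tert-butyl(3-{(2S,3S)-2-methyl-3-[3-(trimethylsilyl)prop-2-yn-1-yl]oxiran-2-yl}propoxy)diphenylsilane, via epoxy triflate 7 (not isolated)
Conditions: Tf2O, 2,6-lutidine, CH2Cl2, −78 °C; then LiC≡CSiMe3 (from HC≡CSiMe3, n-BuLi), THF–DMPU, −78 °C
Reagents that add atoms: ethynyltrimethylsilane, C#C[Si](C)(C)C
Why: The primary triflate is displaced by the acetylide (SN2) at −78 °C faster than the trisubstituted epoxide is opened, so both stereocentres are carried through unchanged.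

Step 5
Reactants: 8 tert-butyl(3-{(2S,3S)-2-methyl-3-[3-(trimethylsilyl)prop-2-yn-1-yl]oxiran-2-yl}propoxy)diphenylsilane
Product: 10 3-[(2S,3S)-3-{3-[(tert-butyldiphenylsilyl)oxy]propyl}-3-methyloxiran-2-yl]-1-(trimethylsilyl)propan-1-one, via alkenylborane 9 (not isolated)
Conditions: (c-C6H11)2BH (from BH3·SMe2, cyclohexene), THF, 0 °C; then Me3NO (anhydrous), THF, 0 °C → rt
Reagents that add atoms: trimethylamine N-oxide, C[N+](C)(C)[O-]
Why: Hydroboration of a 1-silylalkyne places boron on the silyl-bearing carbon, and amine-oxide oxidation of the alkenylborane gives the acylsilane without base, which spares the epoxide and the acylsilane.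

Step 6
Reactants: 10 3-[(2S,3S)-3-{3-[(tert-butyldiphenylsilyl)oxy]propyl}-3-methyloxiran-2-yl]-1-(trimethylsilyl)propan-1-one (two molecules)
Product: 12 (3Z,7Z)-1,10-bis[(2S,3S)-3-{3-[(tert-butyldiphenylsilyl)oxy]propyl}-3-methyloxiran-2-yl]-3,8-bis[(trimethylsilyl)oxy]deca-3,7-diene, via siloxyallyllithium 11 (not isolated)
Conditions: CH2=CHBr, t-BuLi (2 equiv), Et2O, −78 °C; then 10, THF, −78 → −45 °C; I2 (0.5 equiv), −78 °C
Reagents that add atoms: vinyl bromide, C=CBr
Why: Vinyllithium adds to the acylsilane, [1,2]-Brook rearrangement of the alkoxide gives the (Z)-siloxyallyl anion, and oxidative coupling of two such anions at their CH2 termini with iodine forms the CH2–CH2 bridge (acylsilane addition, Brook rearrangement and oxidative dimerisation in one flask).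

Step 7
Reactants: 12 (3Z,7Z)-bis(epoxy) bis(silyl enol ether)
Product: 13 1,2-bis[(1S,2S,3S)-2-{3-[(tert-butyldiphenylsilyl)oxy]propyl}-3-hydroxy-2-methyl-6-oxocyclohexyl]ethane
Conditions: MeAlCl2, CH2Cl2, −94 → −78 °C; aq. KNaC4H4O6 work-up
Reagents that add atoms: none
Why: Two-directional Lewis-acid epoxide-opening cyclisation terminated by silyl enol ethers: each enol carbon attacks the activated epoxide at its tertiary carbon with inversion through a chair transition state (C–O and bridge CH2 equatorial, the latter fixed by the Z enol geometry), so the four new ring stereocentres follow from the two epoxides.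

Step 8
Reactants: 13 twofold-symmetric diketone diol
Product: 14 1,2-bis[(1S,2S,3S)-2-{3-[(tert-butyldiphenylsilyl)oxy]propyl}-3-[(2-methoxypropan-2-yl)oxy]-2-methyl-6-oxocyclohexyl]ethane
Conditions: 2-methoxypropene, PPTS (cat.), CH2Cl2, 0 °C
Reagents that add atoms: 2-methoxypropene, COC(C)=C
Why: Acid-catalysed mixed-ketal formation masks both secondary alcohols with a group that already carries the future C(CH3)2 carbon of the oxepanones and tolerates the basic and hydridic steps ahead.

Step 9
Reactants: 14 twofold-symmetric bis(ketal) diketone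
Product: 15 keto alcohol (ring A: C6 now C(OH)CH3 with OH axial, cis to the C2 methyl; ring B unchanged ketone)
Conditions: CeCl3 (anhydrous), MeLi (1 equiv), THF, −78 °C
Reagents that add atoms: methyllithium, C[Li]
Why: Organocerium 1,2-addition without enolisation: in the chair locked by the equatorial bridge, side chain and C3–O groups the axial C2 methyl blocks axial attack, so CH3 enters equatorially and the new OH is axial; the two ketones of 14 are equivalent, so the mono-adduct forms statistically and unreacted 14 is recovered and recycled.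

Step 10
Reactants: 15 keto alcohol
Product: 16 exocyclic alkene (ring B C=O converted into C=CH2)
Conditions: Cp2TiMe2, toluene–THF, 70 °C, dark
Reagents that add atoms: dimethyltitanocene, C[Ti](C)(C1C=CC=C1)C1C=CC=C1
Why: Petasis methylenation (titanium methylidene generated thermally) converts the hindered ketone under non-basic conditions, so the adjacent bridge-bearing stereocentre is not epimerised.

Step 11
Reactants: 16 exocyclic alkene
Product: 17 spiro-epoxide (ring B, epoxide oxygen equatorial, trans to the C2 methyl)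
Conditions: mCPBA, NaHCO3, CH2Cl2, 0 °C
Reagents that add atoms: 3-chloroperoxybenzoic acid, OOC(=O)c1cccc(Cl)c1
Why: Peracid epoxidation of the exocyclic alkene from the equatorial direction, because the axial face is shielded by the syn-axial C2 methyl; this places oxygen in the opposite sense to step 9.

Step 12
Reactants: 17 spiro-epoxide
Product: 18 bis(tertiary alcohol) (ring A OH axial, ring B OH equatorial with axial CH3)
Conditions: LiAlH4, THF, 0 °C → rt
Reagents that add atoms: none
Why: Hydride opens the 1,1-disubstituted epoxide at CH2 (SN2), leaving the equatorial tertiary alcohol, so ring B is epimeric to ring A at this carbon.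

Step 13
Reactants: 18 bis(tertiary alcohol)
Product: 19 bis(tertiary acetate)
Conditions: LiN(SiMe3)2, THF, −78 °C; Ac2O, −78 → 0 °C
Reagents that add atoms: acetic anhydride, CC(=O)OC(C)=O
Why: The hindered tertiary lithium alkoxides are acylated by Ac2O under basic conditions that leave the acid-labile mixed ketals and the silyl ethers intact.

Step 14
Reactants: 19 bis(tertiary acetate)
Product: 20 bis(prop-1-en-2-yl ether)
Conditions: Me3SiOTf, i-Pr2NEt, CH2Cl2, −20 → 0 °C
Reagents that add atoms: none
Why: The silyl triflate ionises each mixed ketal by loss of the less hindered methoxy group as MeOSiMe3, and the amine deprotonates the oxocarbenium ion to the enol ether (ketal-to-enol-ether elimination).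

Step 15
Reactants: 20 bis(prop-1-en-2-yl ether)
Product: 21 diol (both CH2CH2CH2OH arms free)
Conditions: Bu4NF, THF, rt
Reagents that add atoms: none
Why: Fluoride cleaves the two primary silyl ethers, while enol ethers and hindered tertiary acetates are stable to it.

Step 16
Reactants: 21 diol
Product: 22 dialdehyde
Conditions: SO3·pyridine, DMSO, i-Pr2NEt, CH2Cl2, 0 °C
Reagents that add atoms: none
Why: Parikh–Doering oxidation gives the dialdehyde under basic conditions that do not hydrolyse the enol ethers.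

Step 17
Reactants: 22 dialdehyde
Product: 25 target (CNP0325605.1), via ring A oxepanone 23 (not isolated), via ring B oxepanone 24 (not isolated)
Conditions: 3-mesityl-4,5-dimethylthiazol-3-ium perchlorate (20 mol%), DBU (40 mol%), 1,4-dioxane (0.01 M), 100 °C
Reagents that add atoms: none
Why: Proposed new method: the carbene adds to each aldehyde to give a Breslow intermediate (acyl anion equivalent) whose nucleophilic carbon bonds to the oxygen-bearing carbon of the neighbouring prop-1-en-2-yl ether while its O–H proton passes to the terminal CH2 (Conia-ene-like transition state with oxocarbenium character), and collapse of the adduct releases ketone and carbene. The closest known reaction type is the NHC-catalysed intramolecular hydroacylation of enol ethers and unactivated alkenes by aromatic aldehydes, which gives five- and six-membered benzo-fused ketones with a fully substituted α-carbon; here it is asked to work with an aliphatic aldehyde and a seven-membered ring. Each oxepan-3-one closes in a 7-exo-trig mode, the former CH2 staying outside the ring as the second methyl of the C(CH3)2 carbon. No stereocentre is formed, and none of the eight existing ones is α to a carbonyl group, so none can epimerise. The step needs Markovnikov regioselectivity, which the ring oxygen secures by stabilising positive charge at the attacked carbon, and it must outrun aldol and acyloin self-condensation, which high dilution and the trans-diequatorial placement of the C–O bond and the CH2CH2CHO arm on each chair should secure. Both rings close in one flask, so two C–C bonds, two ketones and two gem-dimethyl carbons arise in one redox-neutral operation.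

**Compound list**

1 | pent-4-yn-1-ol | C#CCCCO | starting material
2 | tert-butyl(pent-4-yn-1-yloxy)diphenylsilane | C#CCCCO[Si](c1ccccc1)(c1ccccc1)C(C)(C)C | intermediate
3 | (E)-{5-[(tert-butyldiphenylsilyl)oxy]-2-methylpent-1-en-1-yl}dimethylalane (not isolated) | C[Al](C)/C=C(\C)CCCO[Si](c1ccccc1)(c1ccccc1)C(C)(C)C | intermediate
4 | lithium butyl{(E)-5-[(tert-butyldiphenylsilyl)oxy]-2-methylpent-1-en-1-yl}dimethylalanate (not isolated) | [Li+].CCCC[Al-](C)(C)/C=C(\C)CCCO[Si](c1ccccc1)(c1ccccc1)C(C)(C)C | intermediate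
5 | (E)-6-[(tert-butyldiphenylsilyl)oxy]-3-methylhex-2-en-1-ol | OC/C=C(\C)CCCO[Si](c1ccccc1)(c1ccccc1)C(C)(C)C | intermediate
6 | [(2S,3S)-3-{3-[(tert-butyldiphenylsilyl)oxy]propyl}-3-methyloxiran-2-yl]methanol | OC[C@@H]1O[C@@]1(C)CCCO[Si](c1ccccc1)(c1ccccc1)C(C)(C)C | intermediate
7 | [(2S,3S)-3-{3-[(tert-butyldiphenylsilyl)oxy]propyl}-3-methyloxiran-2-yl]methyl trifluoromethanesulfonate (not isolated) | O=S(=O)(OC[C@@H]1O[C@@]1(C)CCCO[Si](c1ccccc1)(c1ccccc1)C(C)(C)C)C(F)(F)F | intermediate
8 | tert-butyl(3-{(2S,3S)-2-methyl-3-[3-(trimethylsilyl)prop-2-yn-1-yl]oxiran-2-yl}propoxy)diphenylsilane | C[Si](C)(C)C#CC[C@@H]1O[C@@]1(C)CCCO[Si](c1ccccc1)(c1ccccc1)C(C)(C)C | intermediate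
9 | (Z)-1-(dicyclohexylboryl)-1-(trimethylsilyl)alkene from 8 (B and Si on the same carbon; not isolated) | C[Si](C)(C)/C(=C\C[C@@H]1O[C@@]1(C)CCCO[Si](c2ccccc2)(c2ccccc2)C(C)(C)C)B(C1CCCCC1)C1CCCCC1 | intermediate
10 | 3-[(2S,3S)-3-{3-[(tert-butyldiphenylsilyl)oxy]propyl}-3-methyloxiran-2-yl]-1-(trimethylsilyl)propan-1-one | C[Si](C)(C)C(=O)CC[C@@H]1O[C@@]1(C)CCCO[Si](c1ccccc1)(c1ccccc1)C(C)(C)C | intermediate
11 | (Z)-siloxyallyllithium from 10 and vinyllithium after Brook rearrangement (not isolated) | [Li]C/C=C(\O[Si](C)(C)C)CC[C@@H]1O[C@@]1(C)CCCO[Si](c1ccccc1)(c1ccccc1)C(C)(C)C | intermediate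
12 | (3Z,7Z)-1,10-bis[(2S,3S)-3-{3-[(tert-butyldiphenylsilyl)oxy]propyl}-3-methyloxiran-2-yl]-3,8-bis[(trimethylsilyl)oxy]deca-3,7-diene | C[Si](C)(C)O/C(CC[C@@H]1O[C@@]1(C)CCCO[Si](c1ccccc1)(c1ccccc1)C(C)(C)C)=C\CC/C=C(\O[Si](C)(C)C)CC[C@@H]1O[C@@]1(C)CCCO[Si](c1ccccc1)(c1ccccc1)C(C)(C)C | intermediate
13 | 1,2-bis[(1S,2S,3S)-2-{3-[(tert-butyldiphenylsilyl)oxy]propyl}-3-hydroxy-2-methyl-6-oxocyclohexyl]ethane | O=C1CC[C@H](O)[C@@](C)(CCCO[Si](c2ccccc2)(c2ccccc2)C(C)(C)C)[C@@H]1CC[C@H]1[C@](C)(CCCO[Si](c2ccccc2)(c2ccccc2)C(C)(C)C)[C@@H](O)CCC1=O | intermediate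
14 | 1,2-bis[(1S,2S,3S)-2-{3-[(tert-butyldiphenylsilyl)oxy]propyl}-3-[(2-methoxypropan-2-yl)oxy]-2-methyl-6-oxocyclohexyl]ethane | O=C1CC[C@H](OC(C)(C)OC)[C@@](C)(CCCO[Si](c2ccccc2)(c2ccccc2)C(C)(C)C)[C@@H]1CC[C@H]1[C@](C)(CCCO[Si](c2ccccc2)(c2ccccc2)C(C)(C)C)[C@@H](OC(C)(C)OC)CCC1=O | intermediate
15 | keto alcohol: ring A (1S,2S,3S,6R)-6-hydroxy-6-methyl (OH axial, cis to the C2 methyl), ring B (2S,3S,4S)-cyclohexanone as in 14 | O[C@]1(C)CC[C@H](OC(C)(C)OC)[C@@](C)(CCCO[Si](c2ccccc2)(c2ccccc2)C(C)(C)C)[C@@H]1CC[C@H]1[C@](C)(CCCO[Si](c2ccccc2)(c2ccccc2)C(C)(C)C)[C@@H](OC(C)(C)OC)CCC1=O | intermediate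
16 | exocyclic alkene: 15 with the ring B carbonyl converted into C=CH2, stereocentres unchanged | O[C@]1(C)CC[C@H](OC(C)(C)OC)[C@@](C)(CCCO[Si](c2ccccc2)(c2ccccc2)C(C)(C)C)[C@@H]1CC[C@H]1[C@](C)(CCCO[Si](c2ccccc2)(c2ccccc2)C(C)(C)C)[C@@H](OC(C)(C)OC)CCC1=C | intermediate
17 | spiro-epoxide: 16 with the ring B C=CH2 epoxidised, epoxide O equatorial (trans to the C2 methyl) | O[C@]1(C)CC[C@H](OC(C)(C)OC)[C@@](C)(CCCO[Si](c2ccccc2)(c2ccccc2)C(C)(C)C)[C@@H]1CC[C@H]1[C@](C)(CCCO[Si](c2ccccc2)(c2ccccc2)C(C)(C)C)[C@@H](OC(C)(C)OC)CC[C@]12OC2 | intermediate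
18 | bis(tertiary alcohol): ring A C6–OH axial (cis to the C2 methyl), ring B C6–OH equatorial with axial CH3; both C3–O as 2-methoxypropan-2-yl ethers, both side chains as silyl ethers | O[C@]1(C)CC[C@H](OC(C)(C)OC)[C@@](C)(CCCO[Si](c2ccccc2)(c2ccccc2)C(C)(C)C)[C@@H]1CC[C@H]1[C@](C)(CCCO[Si](c2ccccc2)(c2ccccc2)C(C)(C)C)[C@@H](OC(C)(C)OC)CC[C@]1(C)O | intermediate
19 | bis(tertiary acetate) of 18 | CC(=O)O[C@]1(C)CC[C@H](OC(C)(C)OC)[C@@](C)(CCCO[Si](c2ccccc2)(c2ccccc2)C(C)(C)C)[C@@H]1CC[C@H]1[C@](C)(CCCO[Si](c2ccccc2)(c2ccccc2)C(C)(C)C)[C@@H](OC(C)(C)OC)CC[C@]1(C)OC(C)=O | intermediate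
20 | bis(prop-1-en-2-yl ether): 19 with both mixed ketals converted into O–C(CH3)=CH2 | CC(=O)O[C@]1(C)CC[C@H](OC(C)=C)[C@@](C)(CCCO[Si](c2ccccc2)(c2ccccc2)C(C)(C)C)[C@@H]1CC[C@H]1[C@](C)(CCCO[Si](c2ccccc2)(c2ccccc2)C(C)(C)C)[C@@H](OC(C)=C)CC[C@]1(C)OC(C)=O | intermediate
21 | diol: 20 with both silyl ethers cleaved (two 3-hydroxypropyl arms) | CC(=O)O[C@]1(C)CC[C@H](OC(C)=C)[C@@](C)(CCCO)[C@@H]1CC[C@H]1[C@](C)(CCCO)[C@@H](OC(C)=C)CC[C@]1(C)OC(C)=O | intermediate
22 | dialdehyde: two 3-oxopropyl arms, two prop-1-en-2-yl ethers, two tertiary acetates | CC(=O)O[C@]1(C)CC[C@H](OC(C)=C)[C@@](C)(CCC=O)[C@@H]1CC[C@H]1[C@](C)(CCC=O)[C@@H](OC(C)=C)CC[C@]1(C)OC(C)=O | intermediate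
23 | mono-cyclised keto aldehyde, oxepan-3-one closed on ring A (not isolated) | CC(=O)O[C@]1(C)CC[C@@H]2OC(C)(C)C(=O)CC[C@@]2(C)[C@@H]1CC[C@H]1[C@](C)(CCC=O)[C@@H](OC(C)=C)CC[C@]1(C)OC(C)=O | intermediate
24 | mono-cyclised keto aldehyde, oxepan-3-one closed on ring B (not isolated) | CC(=O)O[C@]1(C)CC[C@H](OC(C)=C)[C@@](C)(CCC=O)[C@@H]1CC[C@H]1[C@]2(C)CCC(=O)C(C)(C)O[C@H]2CC[C@]1(C)OC(C)=O | intermediate
25 | (5aS,6S,7R,9aS)-6-{2-[(5aS,6S,7S,9aS)-7-acetoxy-2,2,5a,7-tetramethyl-3-oxodecahydro-1-benzoxepin-6-yl]ethyl}-2,2,5a,7-tetramethyl-3-oxodecahydro-1-benzoxepin-7-yl acetate (CNP0325605.1) | CC(=O)O[C@]1(C)CC[C@@H]2OC(C)(C)C(=O)CC[C@@]2(C)[C@@H]1CC[C@H]1[C@]2(C)CCC(=O)C(C)(C)O[C@H]2CC[C@]1(C)OC(C)=O | target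

**Step count and risks**

Total step count: 17. Longest linear sequence: 17 steps (1 → 25; the route is linear and becomes two-directional from step 6).

Steps most likely to fail:

Step 17 (Proposed new method). Intermolecular acyloin or aldol condensation of the aliphatic aldehydes, or hydrolytic loss of the enol ethers, may outrun the slow seven-membered closure. The fallback uses known chemistry, sets out from 22 and returns at 25. Wittig methylenation of both aldehydes (Ph3P=CH2, THF, −78 → 0 °C) gives the bis(terminal alkene) F1. Ring-closing enol ether–olefin metathesis with the second-generation Grubbs catalyst (H2IMes)(PCy3)Cl2Ru=CHPh in toluene at 70 °C joins the same two carbons as a C=C bond with loss of ethylene and gives the bis(cyclic enol ether) F2. Epoxidation with dimethyldioxirane at −78 °C gives the bis(epoxy ether) F3, which AlMe3 opens at the ring-oxygen-bearing carbon to deliver the second methyl group, giving the bis(3-hydroxy-2,2-dimethyloxepane) F4. Dess–Martin oxidation of the two secondary alcohols then gives 25.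

Step 6. The alkoxide or the allyl anion may open the neighbouring epoxide before Brook rearrangement and coupling, or the oxidative coupling may join the wrong (oxygen-bearing) termini. The fallback sets out from 6 and returns at 12. The triflate 7 is made as in step 4 and alkylates the lithium enolate of N-methoxy-N-methylacetamide to give the Weinreb amide F5. Vinylmagnesium bromide converts it into the vinyl ketone F6. Reductive tail-to-tail coupling of two molecules with SmI2 in THF–HMPA at −78 °C in the presence of Me3SiCl traps both enolates and gives 12.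

Step 14. The silyl triflate may ionise the wrong C–O bond (loss of the whole ketal, i.e. deprotection) or attack the tertiary acetates. The fallback sets out from 18 and returns at 20, and builds the enol ethers by ester methylenation instead. Methanolysis of the mixed ketals (PPTS, MeOH) gives the tetraol F7. Ac2O in pyridine acetylates only the two secondary hydroxyls, giving the diacetate F8. Petasis methylenation of the two acetate carbonyls (Cp2TiMe2, toluene, 70 °C) gives the bis(prop-1-en-2-yl ether) diol F9. Acetylation of the two tertiary alkoxides as in step 13 gives 20.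

Further compounds

F1 | step 17 | bis(terminal alkene): 22 with both CH=O groups converted into CH=CH2 | CC(=O)O[C@]1(C)CC[C@H](OC(C)=C)[C@@](C)(CCC=C)[C@@H]1CC[C@H]1[C@](C)(CCC=C)[C@@H](OC(C)=C)CC[C@]1(C)OC(C)=O
F2 | step 17 | bis(cyclic enol ether): two 2-methyl-4,5-dihydrooxepine rings (C2=C3) fused to the cyclohexanes | CC(=O)O[C@]1(C)CC[C@@H]2OC(C)=CCC[C@@]2(C)[C@@H]1CC[C@H]1[C@]2(C)CCC=C(C)O[C@H]2CC[C@]1(C)OC(C)=O
F3 | step 17 | bis(2,3-epoxy-2-methyloxepane) (epoxide configuration not controlled, removed later) | CC(=O)O[C@]1(C)CC[C@@H]2OC3(C)OC3CC[C@@]2(C)[C@@H]1CC[C@H]1[C@]2(C)CCC3OC3(C)O[C@H]2CC[C@]1(C)OC(C)=O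
F4 | step 17 | bis(3-hydroxy-2,2-dimethyloxepane) diacetate (carbinol configuration not controlled, removed by oxidation) | CC(=O)O[C@]1(C)CC[C@@H]2OC(C)(C)C(O)CC[C@@]2(C)[C@@H]1CC[C@H]1[C@]2(C)CCC(O)C(C)(C)O[C@H]2CC[C@]1(C)OC(C)=O
F5 | step 6 | 3-[(2S,3S)-3-{3-[(tert-butyldiphenylsilyl)oxy]propyl}-3-methyloxiran-2-yl]-N-methoxy-N-methylpropanamide | CON(C)C(=O)CC[C@@H]1O[C@@]1(C)CCCO[Si](c1ccccc1)(c1ccccc1)C(C)(C)C
F6 | step 6 | 5-[(2S,3S)-3-{3-[(tert-butyldiphenylsilyl)oxy]propyl}-3-methyloxiran-2-yl]pent-1-en-3-one | C=CC(=O)CC[C@@H]1O[C@@]1(C)CCCO[Si](c1ccccc1)(c1ccccc1)C(C)(C)C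
F7 | step 14 | tetraol: 18 with both mixed ketals removed (two secondary, two tertiary OH) | O[C@]1(C)CC[C@H](O)[C@@](C)(CCCO[Si](c2ccccc2)(c2ccccc2)C(C)(C)C)[C@@H]1CC[C@H]1[C@](C)(CCCO[Si](c2ccccc2)(c2ccccc2)C(C)(C)C)[C@@H](O)CC[C@]1(C)O
F8 | step 14 | di(secondary acetate) of F7, tertiary OH free | O[C@]1(C)CC[C@H](OC(C)=O)[C@@](C)(CCCO[Si](c2ccccc2)(c2ccccc2)C(C)(C)C)[C@@H]1CC[C@H]1[C@](C)(CCCO[Si](c2ccccc2)(c2ccccc2)C(C)(C)C)[C@@H](OC(C)=O)CC[C@]1(C)O
F9 | step 14 | bis(prop-1-en-2-yl ether) of F7, tertiary OH free | O[C@]1(C)CC[C@H](OC(C)=C)[C@@](C)(CCCO[Si](c2ccccc2)(c2ccccc2)C(C)(C)C)[C@@H]1CC[C@H]1[C@](C)(CCCO[Si](c2ccccc2)(c2ccccc2)C(C)(C)C)[C@@H](OC(C)=C)CC[C@]1(C)O
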